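## Structural features

The target is a C20 dibromide built from three rings. Ring A (C1, C2, C3, C4, C4a, C8a) is a cyclohexenone with the C2 ketone conjugated to C3=C4. Ring B (C4a, C5, C6, C7, C8, C8a) is a cyclohexane trans-fused to it. Ring C (C1'–C5') is a cyclopentane joined through its quaternary C1' to the sp2 carbon C3.

Ring B carries four contiguous stereocentres. The C4a hydroxyl and the C8a methyl are trans and both axial. The C5 hydroxyl is axial and trans to the C4a hydroxyl, with the C5 methyl equatorial. The C8 bromine is equatorial and cis to the angular methyl. Ring C carries the quaternary C1' (methyl, C3) next to the gem-dimethyl C2', and the C3' bromide cis to the decalin substituent. The two stereochemical clusters are separated by the planar C3, so neither can control the other.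

The fragile groups are the two secondary bromides, both on neopentylic carbons (elimination, Wagner–Meerwein shift), the tertiary 4a,5-diol and the γ-hydroxy enone.

The real difficulties are:
- three quaternary carbons, two of them adjacent (C1', C2');
- a C–Br bond of defined configuration beside each quaternary block;
- the trans-diaxial diol at a ring fusion.

The key step uses the fact that C1' is a methyl-bearing quaternary carbon that lies next to C2' in a five-membered ring and carries the two-carbon arm C3–C2. Opened at C1'–C2', it is the tertiary methine of (S)-citronellol, which can be converted to the quaternary centre by C–H insertion without loss of configuration.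

## Logic of the disconnections

32 ⇒ 31 ⇒ 30. The C5–O and C4a–O bonds are cut back to one tetrasubstituted olefin (C4a=C5). The trans-diaxial diol is the Fürst–Plattner product of an epoxide, and the angular C8a methyl is the only element needed to choose the face. This removes two stereocentres and two oxygens. The forward steps must epoxidise the γ,δ-olefin of a dienone in preference to the α,β-olefin and open the epoxide at C5.

30 ⇒ 28. The C3=C4 bond is cut as an aldol condensation between the C3 methylene of a C2 ketone and a C4 aldehyde. This opens ring A and leaves a monocyclic ring B. The forward step needs enolisation toward the hindered C3; the alternative enolisation toward C1 has no ring-forming outlet.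

28 ⇒ 27 ⇒ 25 ⇒ 24 ⇒ 23. The formyl carbon C4 is cut from C4a (carbonylation of an enol triflate). The C2 ketone is traced to a 1,1-disubstituted olefin, and the C5 methyl to an enolate alkylation. The ring B ketone in 23 has only one enolisable position (C5), so both enolate steps are regiospecific. The C2 carbonyl must stay masked until the triflate is in place.

23 ⇒ 22. Both C–Br bonds are cut to carbinols of inverted configuration. The demand is SN2 displacement at two neopentylic secondary carbons without ionisation.

22 ⇒ 21. The C8–H bond is cut: 22 is the product of reducing one of the two carbonyls of a 2,2-disubstituted 1,3-dione. One reagent-controlled reduction therefore fixes C8 and C8a together. The demand is group and face selectivity.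

21 ⇒ 19 + 20. The C1–C8a bond is cut as an allylic alkylation of a stabilised dione enolate. This is the only fragment union, and it forms the quaternary C8a at a stage where it is not yet stereogenic. The electrophile must carry C2 as a masked ketone, because a free ketone would compete in the reduction that follows.

19 ⇒ 18 ⇒ 16. C1 and the sacrificial methylene carbon are both cut from C2, which returns to an ester carbon. The two-carbon arm of ring C thus stays C3–C2 throughout.

16 ⇒ 15 ⇒ 14 ⇒ 13. The C3' carbinol is traced to a ketone flanked by a quaternary and a methylene carbon, a good substrate for reagent-controlled reduction. The ester is traced to the silyl-protected primary alcohol.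

13 ⇒ 12 ⇒ 11 ⇒ 10 ⇒ 9. The two C2' methyl groups are traced to one C-methylation and to the ester carbon of a cyclic β-keto ester. The acceptor group of the key step is thus used, not discarded.

9 ⇒ 8. The C1'–C2' bond is cut. This opens ring C and turns the quaternary stereocentre into a tertiary C–H centre. The forward step must insert into that one C–H bond with retention.

8 ⇒ 7 ⇒ 4 + 5 ⇒ 2 ⇒ 1. The diazo group, the malonyl two-carbon unit and the silyl group are removed in turn. The trisubstituted olefin of 1 is the latent carboxyl carbon that becomes C3'.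

## Other disconnections considered

Alternative 1: The two oxygen atoms of ring A (C2–O and C4a–O) are cut back to molecular oxygen. Forward, sensitised photooxygenation of the ring A diene A2 would give the bridged endoperoxide A1, and base-induced Kornblum–DeLaMare rearrangement of A1 would give 32 directly.
- In favour: both ring A oxygens arrive in the last two operations without acid. The rearrangement can go only one way because C4a bears no hydrogen. The bromides are not at risk.
- Against: A2 must already contain the C5 tertiary carbinol, both bromides and a regiodefined homoannular diene carrying the bulky C1' group. Ene reaction at the C1 methylene competes with the cycloaddition.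
- Comparison: facial control comes from the C8a methyl in both plans, so they are equal there. The alternative is the better of the two in avoiding cationic character at C5. It is not shorter, because ring A and C5 must still be made first, whereas the chosen plan takes both the C4a and the C5 oxygen from one olefin. It does not address C1' and is compatible with the insertion, not a replacement for it.

Alternative 2: The C4a–C8a and C8–Br bonds are cut. Forward, a bromonium source would add to the distal olefin of the acyclic cyano dienyl acetate A4, and the proximal olefin would close ring B to give A3.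
- In favour: one step makes ring B, the quaternary C8a and the equatorial bromide cis to the methyl group, through anti addition in a chair. On the C8–Br bond this is clearly the better plan, since the chosen route needs a displacement at a neopentylic carbinol. A3 also holds C4 and the C4a=C5 olefin, which the chosen route reaches only after several steps.
- Against: the cyclisation gives racemic material unless the bromonium source is chiral, and enantiocontrol in this reaction class is not dependable; union with enantiopure ring C would give diastereomer mixtures. Proton loss after cyclisation can give olefin isomers. The nitrile places C2 on the ring B fragment, so ring A would need a carbanion at C3 next to the quaternary C1', which the two-carbon arm of the insertion product does not provide.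
- Comparison: better on step count for ring B and on the bromide; worse on absolute configuration and on the fragment union.

Alternative 3: The C1' methyl is cut as a cyclopropane methylene. Forward, Et2Zn and CH2I2 would cyclopropanate the cyclopentenol A6 on the hydroxyl face to give A5, and reductive opening of the C5'–CH2 bond of A5 would reveal the methyl group.
- In favour: one catalytic asymmetric reduction sets C3', and C3' then sets C1'. The hydroxyl ends cis to the future methyl, which is exactly the epimer needed for inversion to the bromide. On this point the alternative is better, because the chosen plan needs a separate reagent-controlled reduction (step 12). The gem-dimethyl group is present from the start, so the ester-to-methyl steps fall away and ring C is reached in fewer steps.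
- Against: regioselective cleavage of one external cyclopropane bond is demanding. The absolute configuration depends on the selectivity of a catalyst, whereas the chosen plan takes C1' from the chiral pool with retention. A6 needs its own synthesis.
- Comparison: both key steps are concerted and stereospecific (equal). The alternative is better on the C1'/C3' relationship and on steps; the chosen plan is better on the certainty of the quaternary configuration.

Key step: step 5

Remark on the structures: 8 and 9 were checked atom by atom against the target and needed no correction. The citronellol-derived centre is S in 1–8 and R from 9 onward only because ring closure changes the CIP priorities; the spatial arrangement is retained.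

Remark on numbering: metal carbenoids, enolates, alkoxyphosphonium ions and boron or aluminium alkoxides are treated as transient species and are not numbered. Neutral intermediates of one-flask sequences are numbered.

Step 1
Reactants: 1 (S)-(−)-citronellol
Product: 2 tert-butyl{[(3S)-3,7-dimethyloct-6-en-1-yl]oxy}dimethylsilane
Conditions: TBSCl, imidazole, DMF, rt
Reagents that add atoms: tert-butyldimethylsilyl chloride, CC(C)(C)[Si](C)(C)Cl
Why: Standard silylation of a primary alcohol; the stereocentre is untouched. The ether is meant to last through the hydride steps and to be cleaved and oxidised in one operation in step 10.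

Step 2
Reactants: 2 tert-butyl{[(3S)-3,7-dimethyloct-6-en-1-yl]oxy}dimethylsilane
Product: 4 (4S)-6-[(tert-butyldimethylsilyl)oxy]-4-methylhexanoic acid, via aldehyde 3 (not isolated)
Conditions: O3, MeCN/H2O, 0 °C; then NaClO2, NaH2PO4, rt
Reagents that add atoms: ozone, [O-][O+]=O; sodium chlorite, [Na+].[O-]Cl=O
Why: Ozonolysis of the trisubstituted olefin in aqueous acetonitrile releases the aldehyde directly, and chlorite oxidation (Pinnick type) in the same flask should give the acid. The hydrogen peroxide from the first stage scavenges hypochlorite, and the stereocentre is remote from the carbonyl and cannot epimerise.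

Step 3
Reactants: 4 (4S)-6-[(tert-butyldimethylsilyl)oxy]-4-methylhexanoic acid; 5 Meldrum's acid
Product: 7 methyl (6S)-8-[(tert-butyldimethylsilyl)oxy]-6-methyl-3-oxooctanoate, via acyl Meldrum's acid 6 (not isolated)
Conditions: DCC, DMAP, CH2Cl2, 0 °C to rt; filter; MeOH, reflux
Reagents that add atoms: methanol, CO
Why: Carbodiimide acylation of Meldrum's acid followed by methanolysis (loss of acetone and CO2 through the acylketene) is the standard two-carbon homologation of an acid to a β-keto ester. The conditions are neutral to mildly basic and leave the silyl ether alone.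

Step 4
Reactants: 7 methyl (6S)-8-[(tert-butyldimethylsilyl)oxy]-6-methyl-3-oxooctanoate
Product: 8 methyl (6S)-8-[(tert-butyldimethylsilyl)oxy]-2-diazo-6-methyl-3-oxooctanoate
Conditions: 4-acetamidobenzenesulfonyl azide, Et3N, MeCN, 0 °C to rt
Reagents that add atoms: 4-acetamidobenzenesulfonyl azide, CC(=O)Nc1ccc(cc1)S(=O)(=O)N=[N+]=[N-]
Why: Regitz diazo transfer to the doubly activated methylene; the sulfonamide by-product is removed by filtration and base wash.

Step 5
Reactants: 8 methyl (6S)-8-[(tert-butyldimethylsilyl)oxy]-2-diazo-6-methyl-3-oxooctanoate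
Product: 9 methyl (5R)-5-{2-[(tert-butyldimethylsilyl)oxy]ethyl}-5-methyl-2-oxocyclopentane-1-carboxylate (C1 epimers and enol)
Conditions: Rh2(OAc)4 (1 mol %), CH2Cl2, rt, slow addition of 8
Reagents that add atoms: none
Why: Rh2(OAc)4 takes up the diazo carbon, nitrogen leaves, and an electrophilic rhodium carbenoid stands at C2' between the ketone and the ester. The carbenoid carbon meets the C1'–H bond in a concerted three-centre transition state, so C1'–C2' forms while the hydrogen moves to C2' and the catalyst is released. The closest known reaction type is the dirhodium-mediated intramolecular 1,5 C–H insertion of α-diazo β-keto esters to 2-alkoxycarbonylcyclopentanones. Ring C closes as a five-membered ring by 1,5-insertion through a chair-like six-membered array (C2', C3', C4', C5', C1', H). C1' is the only stereocentre that matters: it is controlled by the citronellol methine itself, because the new bond enters where the hydrogen was and the configuration is retained. C2' forms as an enolisable mixture that disappears when it becomes the gem-dimethyl carbon. The step needs site selectivity for the tertiary 1,5 C–H bond. The substrate secures it because this is the most electron-rich C–H bond and the only one at five-ring distance; the secondary C–H bonds would give a six-membered ring, and the O–CH2 hydrogens would give a seven-membered ring. The silyloxy oxygen is two carbons from the methine, so its inductive deactivation should be small, and slow addition at low catalyst loading suppresses carbene dimerisation.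

Step 6
Reactants: 9 methyl (5R)-5-{2-[(tert-butyldimethylsilyl)oxy]ethyl}-5-methyl-2-oxocyclopentane-1-carboxylate
Product: 10 methyl (5R)-5-{2-[(tert-butyldimethylsilyl)oxy]ethyl}-1,5-dimethyl-2-oxocyclopentane-1-carboxylate (C1 epimers)
Conditions: K2CO3, MeI, acetone, reflux
Reagents that add atoms: iodomethane, CI
Why: C-Alkylation of a cyclic β-keto ester enolate; the ester confines methylation to C2' and not C4'. The configuration of the new centre is irrelevant, because C2' ends as CMe2.

Step 7
Reactants: 10 methyl (5R)-5-{2-[(tert-butyldimethylsilyl)oxy]ethyl}-1,5-dimethyl-2-oxocyclopentane-1-carboxylate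
Product: 11 (3R)-3-{2-[(tert-butyldimethylsilyl)oxy]ethyl}-2-(hydroxymethyl)-2,3-dimethylcyclopentan-1-ol (mixture at C1 and C2)
Conditions: LiAlH4, THF, 0 °C to rt
Reagents that add atoms: none
Why: Hydride reduction of the ester and the ketone to the 1,3-diol; a non-enolisable β-keto ester cannot undergo retro-Claisen cleavage by enolate formation. The diastereomers are carried on together because both extra centres are removed later.

Step 8
Reactants: 11 (3R)-3-{2-[(tert-butyldimethylsilyl)oxy]ethyl}-2-(hydroxymethyl)-2,3-dimethylcyclopentan-1-ol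
Product: 12 [(2R)-2-{2-[(tert-butyldimethylsilyl)oxy]ethyl}-5-hydroxy-1,2-dimethylcyclopentyl]methyl 4-methylbenzenesulfonate (mixture at C1 and C5)
Conditions: TsCl, pyridine, DMAP (cat.), CH2Cl2, 0 °C
Reagents that add atoms: 4-methylbenzenesulfonyl chloride, Cc1ccc(cc1)S(Cl)(=O)=O
Why: Sulfonylation occurs at oxygen, so the primary hydroxyl should react well ahead of the secondary one, which is flanked by a quaternary carbon.

Step 9
Reactants: 12 [(2R)-2-{2-[(tert-butyldimethylsilyl)oxy]ethyl}-5-hydroxy-1,2-dimethylcyclopentyl]methyl 4-methylbenzenesulfonate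
Product: 13 (3R)-3-{2-[(tert-butyldimethylsilyl)oxy]ethyl}-2,2,3-trimethylcyclopentan-1-ol (C1 epimers)
Conditions: LiEt3BH, THF, 0 °C to reflux
Reagents that add atoms: none
Why: LiEt3BH is the hydride of choice for SN2 reduction of neopentyl-type sulfonates, and it turns the former ester carbon into the second C2' methyl. C2' ceases to be a stereocentre.

Step 10
Reactants: 13 (3R)-3-{2-[(tert-butyldimethylsilyl)oxy]ethyl}-2,2,3-trimethylcyclopentan-1-ol
Product: 14 2-[(1R)-1,2,2-trimethyl-3-oxocyclopentyl]acetic acid
Conditions: CrO3, H2SO4, H2O, acetone, 0 °C to rt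
Reagents that add atoms: water, O
Why: Jones oxidation: the acidic medium cleaves the primary silyl ether, the liberated alcohol is oxidised through the aldehyde hydrate to the acid, and the secondary alcohol gives the ketone. Both C3' epimers converge on one compound.

Step 11
Reactants: 14 2-[(1R)-1,2,2-trimethyl-3-oxocyclopentyl]acetic acid
Product: 15 methyl 2-[(1R)-1,2,2-trimethyl-3-oxocyclopentyl]acetate
Conditions: MeOH, H2SO4 (cat.), 65 °C
Reagents that add atoms: methanol, CO
Why: Fischer esterification of an unhindered CH2CO2H group; the ketone between a quaternary and a methylene carbon is too hindered to hold a ketal through aqueous work-up.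

Step 12
Reactants: 15 methyl 2-[(1R)-1,2,2-trimethyl-3-oxocyclopentyl]acetate
Product: 16 methyl 2-[(1R,3S)-3-hydroxy-1,2,2-trimethylcyclopentyl]acetate
Conditions: (R)-2-methyl-CBS-oxazaborolidine (20 mol %), BH3·SMe2, THF, −20 °C
Reagents that add atoms: none
Why: Corey–Bakshi–Shibata reduction of a ketone flanked by a quaternary carbon (large) and a methylene (small). With the (R)-catalyst the hydride should enter on the face of the arm and give the (S)-carbinol, hydroxyl cis to the C1' methyl, which is the epimer needed for inversion in step 17. The substrate bias (methyl against CH2CO2Me, both 1,3 to the carbonyl) is weak, so reagent control should dominate; the ester is inert to borane at this temperature.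

Step 13
Reactants: 16 methyl 2-[(1R,3S)-3-hydroxy-1,2,2-trimethylcyclopentyl]acetate
Product: 18 (1S,3R)-2,2,3-trimethyl-3-{2-[(trimethylsilyl)methyl]prop-2-en-1-yl}cyclopentan-1-ol, via bis-silyl carbinol 17 (not isolated)
Conditions: Me3SiCH2MgCl (5 equiv), CeCl3, THF, −78 °C to rt; then SiO2, CH2Cl2
Reagents that add atoms: (trimethylsilyl)methylmagnesium chloride, C[Si](C)(C)C[Mg]Cl
Why: Double addition of the cerium-modified Grignard reagent to the ester gives the bis(β-silyl) tertiary carbinol, and mild acid effects Peterson elimination to the 2-substituted allylsilane. C2 thereby gains C1 and a methylene mask for its future carbonyl; the free hydroxyl only consumes one equivalent of reagent.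

Step 14
Reactants: 18 (1S,3R)-2,2,3-trimethyl-3-{2-[(trimethylsilyl)methyl]prop-2-en-1-yl}cyclopentan-1-ol
Product: 19 (1S,3R)-3-[2-(bromomethyl)prop-2-en-1-yl]-2,2,3-trimethylcyclopentan-1-ol
Conditions: NBS, propylene oxide, CH2Cl2, −78 °C
Reagents that add atoms: N-bromosuccinimide, BrN1C(=O)CCC1=O
Why: Electrophilic bromodesilylation of an allylsilane (attack at the olefin terminus, loss of the silyl group). The allyl unit is symmetrical about C2, so the transposition gives a single allylic bromide; the C3' hydroxyl is trans to the arm and cannot cyclise onto the bromonium ion.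

Step 15
Reactants: 19 (1S,3R)-3-[2-(bromomethyl)prop-2-en-1-yl]-2,2,3-trimethylcyclopentan-1-ol; 20 2-methylcyclohexane-1,3-dione
Product: 21 2-(2-{[(1R,3S)-3-hydroxy-1,2,2-trimethylcyclopentyl]methyl}prop-2-en-1-yl)-2-methylcyclohexane-1,3-dione
Conditions: 20, NaH, THF, 0 °C; then 19, Pd(PPh3)4 (5 mol %), rt to 50 °C
Reagents that add atoms: none
Why: Tsuji–Trost allylation: the soft dione enolate attacks the π-allyl complex of divalent palladium, whose two termini are identical, and forms C1–C8a. Any O-allylated material re-ionises under the catalyst and is funnelled to the C-allyl product; C8a is not yet stereogenic.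

Step 16
Reactants: 21 2-(2-{[(1R,3S)-3-hydroxy-1,2,2-trimethylcyclopentyl]methyl}prop-2-en-1-yl)-2-methylcyclohexane-1,3-dione
Product: 22 (2R,3R)-3-hydroxy-2-(2-{[(1R,3S)-3-hydroxy-1,2,2-trimethylcyclopentyl]methyl}prop-2-en-1-yl)-2-methylcyclohexan-1-one
Conditions: (S)-2-methyl-CBS-oxazaborolidine (30 mol %), catecholborane (2.2 equiv), toluene, −78 °C
Reagents that add atoms: none
Why: Desymmetrising Corey–Bakshi–Shibata reduction of a 2,2-disubstituted 1,3-dione. The (S)-catalyst (quaternary carbon as large group) should give the (R)-carbinol, and hydride should add anti to the bulky allyl-type substituent, so the hydroxyl is cis to the C1 arm and trans to the C8a methyl. C8 and C8a are set together, stereoisomers are diastereomers of 22 because ring C is enantiopure, and catecholborane is chosen because it does not hydroborate the olefin at this temperature.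

Step 17
Reactants: 22 (2R,3R)-3-hydroxy-2-(2-{[(1R,3S)-3-hydroxy-1,2,2-trimethylcyclopentyl]methyl}prop-2-en-1-yl)-2-methylcyclohexan-1-one
Product: 23 (2S,3S)-3-bromo-2-(2-{[(1R,3R)-3-bromo-1,2,2-trimethylcyclopentyl]methyl}prop-2-en-1-yl)-2-methylcyclohexan-1-one
Conditions: CBr4, P(n-C8H17)3, 1-methylcyclohexene, toluene, 70 °C
Reagents that add atoms: tetrabromomethane, BrC(Br)(Br)Br
Why: Appel reaction: each carbinol is activated as an alkoxyphosphonium ion and displaced by bromide with inversion. This should give C3'–Br cis to the arm and C8–Br cis to the C8a methyl. The trialkylphosphine in a non-polar solvent is the protocol used for neopentylic carbinols because it disfavours ionisation and methyl shift; the olefin scavenges traces of HBr.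

Step 18
Reactants: 23 (2S,3S)-3-bromo-2-(2-{[(1R,3R)-3-bromo-1,2,2-trimethylcyclopentyl]methyl}prop-2-en-1-yl)-2-methylcyclohexan-1-one
Product: 24 (2S,3S)-3-bromo-2-(2-{[(1R,3R)-3-bromo-1,2,2-trimethylcyclopentyl]methyl}prop-2-en-1-yl)-2,6-dimethylcyclohexan-1-one (C6 epimers)
Conditions: LiN(i-Pr)2, THF, −78 °C; MeI, −78 to −20 °C
Reagents that add atoms: iodomethane, CI
Why: Enolate methylation at C5, the only enolisable position because C8a is quaternary and C2 is still an olefin. The bromide at C8 cannot be lost by E1cB (no hydrogen at C8a), and neopentylic secondary bromides are poor E2 substrates at this temperature.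

Step 19
Reactants: 24 (2S,3S)-3-bromo-2-(2-{[(1R,3R)-3-bromo-1,2,2-trimethylcyclopentyl]methyl}prop-2-en-1-yl)-2,6-dimethylcyclohexan-1-one
Product: 25 (5S,6S)-5-bromo-6-(2-{[(1R,3R)-3-bromo-1,2,2-trimethylcyclopentyl]methyl}prop-2-en-1-yl)-2,6-dimethylcyclohex-1-en-1-yl trifluoromethanesulfonate
Conditions: KN(SiMe3)2, THF, −78 °C; PhNTf2, −78 to 0 °C
Reagents that add atoms: N-phenylbis(trifluoromethanesulfonimide), FC(F)(F)S(=O)(=O)N(c1ccccc1)S(=O)(=O)C(F)(F)F
Why: O-Triflation of the only possible enolate gives the tetrasubstituted enol triflate, as for 2,2,6-trisubstituted cyclohexanones in general; the C5 epimers converge.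

Step 20
Reactants: 25 (5S,6S)-5-bromo-6-(2-{[(1R,3R)-3-bromo-1,2,2-trimethylcyclopentyl]methyl}prop-2-en-1-yl)-2,6-dimethylcyclohex-1-en-1-yl trifluoromethanesulfonate
Product: 27 (5S,6S)-5-bromo-6-{3-[(1R,3R)-3-bromo-1,2,2-trimethylcyclopentyl]-2-oxopropyl}-2,6-dimethylcyclohex-1-en-1-yl trifluoromethanesulfonate, via diol 26 (not isolated)
Conditions: OsO4 (2 mol %), NaIO4, 2,6-lutidine, dioxane/H2O, rt
Reagents that add atoms: osmium tetroxide, O=[Os](=O)(=O)=O; sodium periodate, [Na+].[O-]I(=O)(=O)=O
Why: Lemieux–Johnson cleavage: OsO4 dihydroxylates the electron-rich 1,1-disubstituted olefin and leaves the electron-poor, tetrasubstituted enol triflate. Periodate cleaves the diol to the C2 ketone. The olefin is removed here so that the acylpalladium species of step 21 has no alkene to add to.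

Step 21
Reactants: 27 (5S,6S)-5-bromo-6-{3-[(1R,3R)-3-bromo-1,2,2-trimethylcyclopentyl]-2-oxopropyl}-2,6-dimethylcyclohex-1-en-1-yl trifluoromethanesulfonate
Product: 28 (5S,6S)-5-bromo-6-{3-[(1R,3R)-3-bromo-1,2,2-trimethylcyclopentyl]-2-oxopropyl}-2,6-dimethylcyclohex-1-ene-1-carbaldehyde
Conditions: Pd(OAc)2 (5 mol %), dppp, CO (1 atm), Et3SiH, Et3N, DMF, 70 °C
Reagents that add atoms: carbon monoxide, [C-]#[O+]
Why: Palladium-catalysed reductive carbonylation (formylation) of an enol triflate: oxidative addition to zerovalent palladium, CO insertion and hydride transfer from the silane give the enal and install C4. Unactivated secondary alkyl bromides do not add to this catalyst, and a silane is used instead of a tin hydride so that no radical debromination can start.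

Step 22
Reactants: 28 (5S,6S)-5-bromo-6-{3-[(1R,3R)-3-bromo-1,2,2-trimethylcyclopentyl]-2-oxopropyl}-2,6-dimethylcyclohex-1-ene-1-carbaldehyde
Product: 30 (8S,8aS)-8-bromo-3-[(1R,3R)-3-bromo-1,2,2-trimethylcyclopentyl]-5,8a-dimethyl-6,7,8,8a-tetrahydronaphthalen-2(1H)-one, via aldol adduct 29 (not isolated)
Conditions: p-TsOH·H2O (cat.), toluene, 80 °C
Reagents that add atoms: none
Why: Intramolecular aldol condensation: the C3 enol of the C2 ketone adds to the C4 aldehyde (6-enolendo, the only ring-forming mode, since C1 attack would give a four-membered ring), and dehydration gives the linear dienone. Acid catalysis keeps the bromides away from base, and no stereocentre is formed.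

Step 23
Reactants: 30 (8S,8aS)-8-bromo-3-[(1R,3R)-3-bromo-1,2,2-trimethylcyclopentyl]-5,8a-dimethyl-6,7,8,8a-tetrahydronaphthalen-2(1H)-one
Product: 31 (4aR,5S,8S,8aS)-8-bromo-3-[(1R,3R)-3-bromo-1,2,2-trimethylcyclopentyl]-4a,5-epoxy-5,8a-dimethyl-4a,5,6,7,8,8a-hexahydronaphthalen-2(1H)-one
Conditions: m-CPBA, NaHCO3, CH2Cl2, 0 °C
Reagents that add atoms: 3-chloroperoxybenzoic acid, OOC(=O)c1cccc(Cl)c1
Why: Prilezhaev epoxidation of the distal, tetrasubstituted γ,δ-olefin of a dienone, which is far more nucleophilic than the α,β-olefin. The peracid should approach anti to the axial C8a methyl, as in the epoxidation of steroidal 5-enes, and so place the oxygen on the face that the C4a hydroxyl needs.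

Step 24
Reactants: 31 (4aR,5S,8S,8aS)-8-bromo-3-[(1R,3R)-3-bromo-1,2,2-trimethylcyclopentyl]-4a,5-epoxy-5,8a-dimethyl-4a,5,6,7,8,8a-hexahydronaphthalen-2(1H)-one
Product: 32 (4aR,5R,8S,8aS)-8-bromo-3-[(1R,3R)-3-bromo-1,2,2-trimethylcyclopentyl]-4a,5-dihydroxy-5,8a-dimethyl-4a,5,6,7,8,8a-hexahydronaphthalen-2(1H)-one (CNP0216929.1)
Conditions: HClO4 (0.5 M aq), THF, 0 °C to rt
Reagents that add atoms: water, O
Why: Acid-catalysed trans-diaxial epoxide opening (Fürst–Plattner): water attacks C5, the tertiary carbon not deactivated by the enone, from the face opposite the oxygen. This gives the axial C5 hydroxyl trans to the retained C4a hydroxyl, with the C5 methyl equatorial. By the same rule an epoxide of the other face would be opened at C4a and give the same diol, so the outcome does not depend on complete facial selectivity in step 23.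

## Compound list

1 | (S)-(−)-citronellol, (3S)-3,7-dimethyloct-6-en-1-ol | CC(C)=CCC[C@H](C)CCO | starting material
2 | tert-butyl{[(3S)-3,7-dimethyloct-6-en-1-yl]oxy}dimethylsilane | CC(C)=CCC[C@H](C)CCO[Si](C)(C)C(C)(C)C | intermediate
3 | (4S)-6-[(tert-butyldimethylsilyl)oxy]-4-methylhexanal | O=CCC[C@H](C)CCO[Si](C)(C)C(C)(C)C | intermediate (not isolated)
4 | (4S)-6-[(tert-butyldimethylsilyl)oxy]-4-methylhexanoic acid | OC(=O)CC[C@H](C)CCO[Si](C)(C)C(C)(C)C | intermediate
5 | Meldrum's acid, 2,2-dimethyl-1,3-dioxane-4,6-dione | CC1(C)OC(=O)CC(=O)O1 | starting material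
6 | 5-{(4S)-6-[(tert-butyldimethylsilyl)oxy]-4-methylhexanoyl}-2,2-dimethyl-1,3-dioxane-4,6-dione | CC1(C)OC(=O)C(C(=O)CC[C@H](C)CCO[Si](C)(C)C(C)(C)C)C(=O)O1 | intermediate (not isolated)
7 | methyl (6S)-8-[(tert-butyldimethylsilyl)oxy]-6-methyl-3-oxooctanoate | COC(=O)CC(=O)CC[C@H](C)CCO[Si](C)(C)C(C)(C)C | intermediate
8 | methyl (6S)-8-[(tert-butyldimethylsilyl)oxy]-2-diazo-6-methyl-3-oxooctanoate | COC(=O)C(=[N+]=[N-])C(=O)CC[C@H](C)CCO[Si](C)(C)C(C)(C)C | intermediate
9 | methyl (5R)-5-{2-[(tert-butyldimethylsilyl)oxy]ethyl}-5-methyl-2-oxocyclopentane-1-carboxylate (C1 epimers and enol) | COC(=O)C1C(=O)CC[C@]1(C)CCO[Si](C)(C)C(C)(C)C | intermediate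
10 | methyl (5R)-5-{2-[(tert-butyldimethylsilyl)oxy]ethyl}-1,5-dimethyl-2-oxocyclopentane-1-carboxylate (C1 epimers) | COC(=O)C1(C)C(=O)CC[C@]1(C)CCO[Si](C)(C)C(C)(C)C | intermediate
11 | (3R)-3-{2-[(tert-butyldimethylsilyl)oxy]ethyl}-2-(hydroxymethyl)-2,3-dimethylcyclopentan-1-ol (mixture at C1 and C2) | OCC1(C)C(O)CC[C@]1(C)CCO[Si](C)(C)C(C)(C)C | intermediate
12 | [(2R)-2-{2-[(tert-butyldimethylsilyl)oxy]ethyl}-5-hydroxy-1,2-dimethylcyclopentyl]methyl 4-methylbenzenesulfonate (mixture at C1 and C5) | Cc1ccc(cc1)S(=O)(=O)OCC1(C)C(O)CC[C@]1(C)CCO[Si](C)(C)C(C)(C)C | intermediate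
13 | (3R)-3-{2-[(tert-butyldimethylsilyl)oxy]ethyl}-2,2,3-trimethylcyclopentan-1-ol (C1 epimers) | CC1(C)C(O)CC[C@]1(C)CCO[Si](C)(C)C(C)(C)C | intermediate
14 | 2-[(1R)-1,2,2-trimethyl-3-oxocyclopentyl]acetic acid | CC1(C)C(=O)CC[C@]1(C)CC(=O)O | intermediate
15 | methyl 2-[(1R)-1,2,2-trimethyl-3-oxocyclopentyl]acetate | CC1(C)C(=O)CC[C@]1(C)CC(=O)OC | intermediate
16 | methyl 2-[(1R,3S)-3-hydroxy-1,2,2-trimethylcyclopentyl]acetate | CC1(C)[C@@H](O)CC[C@]1(C)CC(=O)OC | intermediate
17 | (1S,3R)-3-{2-hydroxy-3-(trimethylsilyl)-2-[(trimethylsilyl)methyl]propyl}-2,2,3-trimethylcyclopentan-1-ol | CC1(C)[C@@H](O)CC[C@]1(C)CC(O)(C[Si](C)(C)C)C[Si](C)(C)C | intermediate (not isolated)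
18 | (1S,3R)-2,2,3-trimethyl-3-{2-[(trimethylsilyl)methyl]prop-2-en-1-yl}cyclopentan-1-ol | CC1(C)[C@@H](O)CC[C@]1(C)CC(=C)C[Si](C)(C)C | intermediate
19 | (1S,3R)-3-[2-(bromomethyl)prop-2-en-1-yl]-2,2,3-trimethylcyclopentan-1-ol | CC1(C)[C@@H](O)CC[C@]1(C)CC(=C)CBr | intermediate
20 | 2-methylcyclohexane-1,3-dione | CC1C(=O)CCCC1=O | starting material
21 | 2-(2-{[(1R,3S)-3-hydroxy-1,2,2-trimethylcyclopentyl]methyl}prop-2-en-1-yl)-2-methylcyclohexane-1,3-dione | CC1(C)[C@@H](O)CC[C@]1(C)CC(=C)CC1(C)C(=O)CCCC1=O | intermediate
22 | (2R,3R)-3-hydroxy-2-(2-{[(1R,3S)-3-hydroxy-1,2,2-trimethylcyclopentyl]methyl}prop-2-en-1-yl)-2-methylcyclohexan-1-one | CC1(C)[C@@H](O)CC[C@]1(C)CC(=C)C[C@]1(C)[C@H](O)CCCC1=O | intermediate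
23 | (2S,3S)-3-bromo-2-(2-{[(1R,3R)-3-bromo-1,2,2-trimethylcyclopentyl]methyl}prop-2-en-1-yl)-2-methylcyclohexan-1-one | CC1(C)[C@H](Br)CC[C@]1(C)CC(=C)C[C@]1(C)[C@@H](Br)CCCC1=O | intermediate
24 | (2S,3S)-3-bromo-2-(2-{[(1R,3R)-3-bromo-1,2,2-trimethylcyclopentyl]methyl}prop-2-en-1-yl)-2,6-dimethylcyclohexan-1-one (C6 epimers) | CC1(C)[C@H](Br)CC[C@]1(C)CC(=C)C[C@]1(C)[C@@H](Br)CCC(C)C1=O | intermediate
25 | (5S,6S)-5-bromo-6-(2-{[(1R,3R)-3-bromo-1,2,2-trimethylcyclopentyl]methyl}prop-2-en-1-yl)-2,6-dimethylcyclohex-1-en-1-yl trifluoromethanesulfonate | CC1(C)[C@H](Br)CC[C@]1(C)CC(=C)C[C@]1(C)[C@@H](Br)CCC(C)=C1OS(=O)(=O)C(F)(F)F | intermediate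
26 | (5S,6S)-5-bromo-6-{3-[(1R,3R)-3-bromo-1,2,2-trimethylcyclopentyl]-2-hydroxy-2-(hydroxymethyl)propyl}-2,6-dimethylcyclohex-1-en-1-yl trifluoromethanesulfonate (carbinol epimers) | CC1(C)[C@H](Br)CC[C@]1(C)CC(O)(CO)C[C@]1(C)[C@@H](Br)CCC(C)=C1OS(=O)(=O)C(F)(F)F | intermediate (not isolated)
27 | (5S,6S)-5-bromo-6-{3-[(1R,3R)-3-bromo-1,2,2-trimethylcyclopentyl]-2-oxopropyl}-2,6-dimethylcyclohex-1-en-1-yl trifluoromethanesulfonate | CC1(C)[C@H](Br)CC[C@]1(C)CC(=O)C[C@]1(C)[C@@H](Br)CCC(C)=C1OS(=O)(=O)C(F)(F)F | intermediate
28 | (5S,6S)-5-bromo-6-{3-[(1R,3R)-3-bromo-1,2,2-trimethylcyclopentyl]-2-oxopropyl}-2,6-dimethylcyclohex-1-ene-1-carbaldehyde | CC1(C)[C@H](Br)CC[C@]1(C)CC(=O)C[C@]1(C)[C@@H](Br)CCC(C)=C1C=O | intermediate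
29 | (8S,8aS)-8-bromo-3-[(1R,3R)-3-bromo-1,2,2-trimethylcyclopentyl]-4-hydroxy-5,8a-dimethyl-3,4,6,7,8,8a-hexahydronaphthalen-2(1H)-one (C3 and C4 unassigned) | CC1(C)[C@H](Br)CC[C@]1(C)C1C(O)C2=C(C)CC[C@H](Br)[C@@]2(C)CC1=O | intermediate (not isolated)
30 | (8S,8aS)-8-bromo-3-[(1R,3R)-3-bromo-1,2,2-trimethylcyclopentyl]-5,8a-dimethyl-6,7,8,8a-tetrahydronaphthalen-2(1H)-one | CC1(C)[C@H](Br)CC[C@]1(C)C1=CC2=C(C)CC[C@H](Br)[C@@]2(C)CC1=O | intermediate
31 | (4aR,5S,8S,8aS)-8-bromo-3-[(1R,3R)-3-bromo-1,2,2-trimethylcyclopentyl]-4a,5-epoxy-5,8a-dimethyl-4a,5,6,7,8,8a-hexahydronaphthalen-2(1H)-one | CC1(C)[C@H](Br)CC[C@]1(C)C1=C[C@]2(O3)[C@]3(C)CC[C@H](Br)[C@@]2(C)CC1=O | intermediate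
32 | (4aR,5R,8S,8aS)-8-bromo-3-[(1R,3R)-3-bromo-1,2,2-trimethylcyclopentyl]-4a,5-dihydroxy-5,8a-dimethyl-4a,5,6,7,8,8a-hexahydronaphthalen-2(1H)-one | CC1(C)[C@H](Br)CC[C@]1(C)C1=C[C@]2(O)[C@](C)(O)CC[C@H](Br)[C@@]2(C)CC1=O | target

## Step count and least certain steps

Total: 24 steps. Longest linear sequence: 24 steps, from 1 to 32; 5 and 20 are purchased and enter in steps 3 and 15.

Step 5 (key step). The most likely failure is loss of material to bimolecular carbene dimerisation or to insertion into adventitious water, and to a lesser extent insertion into a secondary C–H bond, because the carbenoid discriminates only by electron density and ring size. A fallback cannot set out from a route intermediate, since every compound before 9 carries C1' as a C–H centre. It sets out from the (R)-valinol-derived auxiliary lactam (3R,7aS)-7a-methyl-3-(propan-2-yl)tetrahydropyrrolo[2,1-b][1,3]oxazol-5(6H)-one F1 and comes back at 14. Enolate methylation (LiN(i-Pr)2, MeI) would give the 6-methyl lactam F2. A second enolate alkylation with tert-butyl(2-iodoethoxy)dimethylsilane would give (3R,6R,7aS)-6-{2-[(tert-butyldimethylsilyl)oxy]ethyl}-6,7a-dimethyl-3-(propan-2-yl)tetrahydropyrrolo[2,1-b][1,3]oxazol-5(6H)-one F3. The second electrophile enters one face of the bicyclic enolate, so the order of the two alkylations decides the quaternary configuration and would be inverted if the other epimer predominated. Reduction with NaAlH2(OCH2CH2OMe)2 and buffered hydrolysis would release the auxiliary and (2R)-2-{2-[(tert-butyldimethylsilyl)oxy]ethyl}-2-methyl-4-oxopentanal F4. KOH in ethanol would close this to (4R)-4-{2-[(tert-butyldimethylsilyl)oxy]ethyl}-4-methylcyclopent-2-en-1-one F5. Double methylation (KOt-Bu, MeI) can occur only at the one enolisable carbon and would give (4S)-4-{2-[(tert-butyldimethylsilyl)oxy]ethyl}-4,5,5-trimethylcyclopent-2-en-1-one F6. Hydrogenation (H2, Pd/C) would give (3R)-3-{2-[(tert-butyldimethylsilyl)oxy]ethyl}-2,2,3-trimethylcyclopentan-1-one F7, and the conditions of step 10 would convert F7 into 14. This gives up the chiral pool for auxiliary control but uses only enolate chemistry.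

Step 17. The most likely failure is elimination or methyl migration in place of substitution, above all at C8, where a cyclohexyl carbon next to a quaternary centre must be attacked from the side of the axial methyl. The fallback sets out from 22 and comes back at 23. It separates activation from displacement: Tf2O and pyridine at −20 °C would give the bis(trifluoromethanesulfonate) of 22, F8, and tetrabutylammonium bromide in toluene at 0 °C would displace both sulfonates with inversion, below the temperature at which E2 becomes competitive. If only one centre responded, the same two-stage method would be applied to the remaining carbinol.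

Step 24. The most likely failure is proton loss from the developing tertiary cation at C5 (allylic alcohol formation) in place of capture by water. The fallback sets out from 30, bypasses 31 and comes back at 32, making the C5 carbinol by carbonyl addition instead of epoxide opening. A Schenck ene reaction of 30 with singlet oxygen (tetraphenylporphyrin, O2, light) can deliver oxygen only to C4a, anti to the C8a methyl, with abstraction of a C5-methyl hydrogen expected to be preferred. It would give the hydroperoxide (4aS,8S,8aS)-8-bromo-3-[(1R,3R)-3-bromo-1,2,2-trimethylcyclopentyl]-4a-hydroperoxy-8a-methyl-5-methylidene-4a,5,6,7,8,8a-hexahydronaphthalen-2(1H)-one F9. PPh3 would reduce F9 to the allylic alcohol (4aS,8S,8aS)-8-bromo-3-[(1R,3R)-3-bromo-1,2,2-trimethylcyclopentyl]-4a-hydroxy-8a-methyl-5-methylidene-4a,5,6,7,8,8a-hexahydronaphthalen-2(1H)-one F10. OsO4 and NaIO4 would cleave the exocyclic olefin to the ketol (4aR,8S,8aS)-8-bromo-3-[(1R,3R)-3-bromo-1,2,2-trimethylcyclopentyl]-4a-hydroxy-8a-methyl-4a,7,8,8a-tetrahydronaphthalene-2,5(1H,6H)-dione F11. MeTi(Oi-Pr)3 adds to α-hydroxy ketones through a chelate in preference to a hindered enone, and it should deliver the methyl group to C5 on the face of the C4a hydroxyl, anti to the angular methyl, to give 32.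

Step 16. The most likely failure is incomplete group or face selection by the catalyst on a dione whose two substituents at C8a differ only beyond the first carbon, together with some over-reduction. The fallback sets out from 21 and comes back at 22. It gives up reagent control: NaBH4 in methanol at −78 °C should reduce anti to the large substituent and give 22 together with its ring B antipodal diastereomer (2S,3S)-3-hydroxy-2-(2-{[(1R,3S)-3-hydroxy-1,2,2-trimethylcyclopentyl]methyl}prop-2-en-1-yl)-2-methylcyclohexan-1-one F12. The two are diastereomers because ring C is enantiopure, so chromatography would separate them, and oxidation of F12 with Dess–Martin periodinane would return 21 for another pass.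

Step 9. The most likely failure is alkoxide-driven Grob fragmentation or oxetane formation from the 1,3-hydroxy sulfonate, because hydride attack at the neopentyl carbon is slow. The fallback sets out from 11, bypasses 12 and comes back at 13. It is a radical deoxygenation that generates no alkoxide: 1,1'-thiocarbonyldiimidazole should acylate the primary hydroxyl to give O-{[(2R)-2-{2-[(tert-butyldimethylsilyl)oxy]ethyl}-5-hydroxy-1,2-dimethylcyclopentyl]methyl} 1H-imidazole-1-carbothioate F13. Bu3SnH with AIBN in toluene at 110 °C (Barton–McCombie) would then reduce the C–O bond to the methyl group.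

## Further compounds

F1 | step 5 | (3R,7aS)-7a-methyl-3-(propan-2-yl)tetrahydropyrrolo[2,1-b][1,3]oxazol-5(6H)-one | CC(C)[C@@H]1CO[C@@]2(C)CCC(=O)N12
F2 | step 5 | (3R,7aS)-6,7a-dimethyl-3-(propan-2-yl)tetrahydropyrrolo[2,1-b][1,3]oxazol-5(6H)-one (C6 epimers) | CC(C)[C@@H]1CO[C@@]2(C)CC(C)C(=O)N12
F3 | step 5 | (3R,6R,7aS)-6-{2-[(tert-butyldimethylsilyl)oxy]ethyl}-6,7a-dimethyl-3-(propan-2-yl)tetrahydropyrrolo[2,1-b][1,3]oxazol-5(6H)-one | CC(C)[C@@H]1CO[C@@]2(C)C[C@@](C)(CCO[Si](C)(C)C(C)(C)C)C(=O)N12
F4 | step 5 | (2R)-2-{2-[(tert-butyldimethylsilyl)oxy]ethyl}-2-methyl-4-oxopentanal | O=C[C@](C)(CCO[Si](C)(C)C(C)(C)C)CC(C)=O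
F5 | step 5 | (4R)-4-{2-[(tert-butyldimethylsilyl)oxy]ethyl}-4-methylcyclopent-2-en-1-one | C1C(=O)C=C[C@]1(C)CCO[Si](C)(C)C(C)(C)C
F6 | step 5 | (4S)-4-{2-[(tert-butyldimethylsilyl)oxy]ethyl}-4,5,5-trimethylcyclopent-2-en-1-one | CC1(C)C(=O)C=C[C@]1(C)CCO[Si](C)(C)C(C)(C)C
F7 | step 5 | (3R)-3-{2-[(tert-butyldimethylsilyl)oxy]ethyl}-2,2,3-trimethylcyclopentan-1-one | CC1(C)C(=O)CC[C@]1(C)CCO[Si](C)(C)C(C)(C)C
F8 | step 17 | (1R,2R)-2-methyl-3-oxo-2-(2-{[(1R,3S)-1,2,2-trimethyl-3-{[(trifluoromethyl)sulfonyl]oxy}cyclopentyl]methyl}prop-2-en-1-yl)cyclohexyl trifluoromethanesulfonate | CC1(C)[C@@H](OS(=O)(=O)C(F)(F)F)CC[C@]1(C)CC(=C)C[C@]1(C)[C@H](OS(=O)(=O)C(F)(F)F)CCCC1=O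
F9 | step 24 | (4aS,8S,8aS)-8-bromo-3-[(1R,3R)-3-bromo-1,2,2-trimethylcyclopentyl]-4a-hydroperoxy-8a-methyl-5-methylidene-4a,5,6,7,8,8a-hexahydronaphthalen-2(1H)-one | CC1(C)[C@H](Br)CC[C@]1(C)C1=C[C@]2(OO)C(=C)CC[C@H](Br)[C@@]2(C)CC1=O
F10 | step 24 | (4aS,8S,8aS)-8-bromo-3-[(1R,3R)-3-bromo-1,2,2-trimethylcyclopentyl]-4a-hydroxy-8a-methyl-5-methylidene-4a,5,6,7,8,8a-hexahydronaphthalen-2(1H)-one | CC1(C)[C@H](Br)CC[C@]1(C)C1=C[C@]2(O)C(=C)CC[C@H](Br)[C@@]2(C)CC1=O
F11 | step 24 | (4aR,8S,8aS)-8-bromo-3-[(1R,3R)-3-bromo-1,2,2-trimethylcyclopentyl]-4a-hydroxy-8a-methyl-4a,7,8,8a-tetrahydronaphthalene-2,5(1H,6H)-dione | CC1(C)[C@H](Br)CC[C@]1(C)C1=C[C@]2(O)C(=O)CC[C@H](Br)[C@@]2(C)CC1=O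
F12 | step 16 | (2S,3S)-3-hydroxy-2-(2-{[(1R,3S)-3-hydroxy-1,2,2-trimethylcyclopentyl]methyl}prop-2-en-1-yl)-2-methylcyclohexan-1-one | CC1(C)[C@@H](O)CC[C@]1(C)CC(=C)C[C@@]1(C)[C@@H](O)CCCC1=O
F13 | step 9 | O-{[(2R)-2-{2-[(tert-butyldimethylsilyl)oxy]ethyl}-5-hydroxy-1,2-dimethylcyclopentyl]methyl} 1H-imidazole-1-carbothioate (mixture at C1 and C5) | S=C(OCC1(C)C(O)CC[C@]1(C)CCO[Si](C)(C)C(C)(C)C)n1ccnc1
A1 | alternative 1 | C2,C4a-endoperoxide of A2, peroxide bridge anti to the C8a methyl | CC1(C)[C@H](Br)CC[C@]1(C)C1=C[C@]2(OO3)[C@](C)(O)CC[C@H](Br)[C@@]2(C)C[C@H]13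
A2 | alternative 1 | (1R,4S,4aS)-4-bromo-7-[(1R,3R)-3-bromo-1,2,2-trimethylcyclopentyl]-1,4a-dimethyl-1,2,3,4,4a,5-hexahydronaphthalen-1-ol | CC1(C)[C@H](Br)CC[C@]1(C)C1=CC[C@]2(C)[C@@H](Br)CC[C@@](C)(O)C2=C1
A3 | alternative 2 | [(5S,6S)-5-bromo-6-(cyanomethyl)-2,6-dimethylcyclohex-1-en-1-yl]methyl acetate | CC(=O)OCC1=C(C)CC[C@H](Br)[C@@]1(C)CC#N
A4 | alternative 2 | (2E,6E)-8-cyano-3,7-dimethylocta-2,6-dien-1-yl acetate | CC(=O)OC/C=C(\C)CC/C=C(\C)CC#N
A5 | alternative 3 | (3S)-2,2-dimethyl-1-{2-[(triisopropylsilyl)oxy]ethyl}bicyclo[3.1.0]hexan-3-ol, cis-fused, C6 methylene syn to the hydroxyl | CC1(C)[C@@H](O)C[C@H]2C[C@@]12CCO[Si](C(C)C)(C(C)C)C(C)C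
A6 | alternative 3 | (1S)-2,2-dimethyl-3-{2-[(triisopropylsilyl)oxy]ethyl}cyclopent-3-en-1-ol | CC1(C)[C@@H](O)CC=C1CCO[Si](C(C)C)(C(C)C)C(C)C
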